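**Strategy.** The ten-membered ring is disconnected at C7–C8. The key step uses the fact that C7 is the β-carbon of the C6–C7–C11–C12 γ-lactone ring and that C8 is oxygenated: a C8 acyl radical adds to C7 of a butenolide whose C6 substituent is the rest of the chain. One operation forms C7–C8, closes the C1–C10 carbocycle and sets C7 trans to C6. The precursor is an open-chain (6S)-butenolide carrying the Z C4=C5 alkene, the silylated 3S carbinol, the 1R,10R epoxide and a C8 Se-phenyl selenoester. Its butenolide double bond is unmasked late from a glutamic-acid-derived lactone.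

Key step: step 15

Remark: atom numbers are the germacrane numbers of the target (ring C1–C10, lactone carbons C11–C12, methylene C13, C14 on C10, C15 on C4) and are kept for all intermediates.
Assumption: hydride reaches the C8 carbonyl of 23 from the outer face, anti to C11 and C14, which gives the 8R alcohol; the fallback for step 16 covers the other outcome.
Assumption: 7, 25, the D-fructose-derived Shi ketone and the reagents named are taken as commercial.

Step 1
Reactants: 1 but-3-yn-1-ol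
Product: 2 1-[(but-3-yn-1-yloxy)methyl]-4-methoxybenzene
Conditions: NaH, PMBCl, Bu4NI (cat.), THF, 0 °C to rt
Reagents that add atoms: 4-methoxybenzyl chloride, COc1ccc(CCl)cc1
Why: Williamson etherification of the primary alkoxide masks the C8 oxygen as an ether that tolerates organoaluminium, organochromium and amide-base steps and is later removed oxidatively.

Step 2
Reactants: 2 1-[(but-3-yn-1-yloxy)methyl]-4-methoxybenzene
Product: 5 (3E)-6-[(4-methoxyphenyl)methoxy]-4-methylhex-3-en-1-ol, via alkenyldimethylalane 3 (not isolated), via lithium alkenylalanate 4 (not isolated)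
Conditions: Me3Al, Cp2ZrCl2 (0.2 equiv), CH2Cl2, 0 °C to rt; volatiles removed; n-BuLi, hexane, 0 °C; ethylene oxide, THF, −30 °C to rt; aq. potassium sodium tartrate
Reagents that add atoms: trimethylaluminium, C[Al](C)C; ethylene oxide, C1CO1
Why: Negishi zirconium-catalysed carboalumination adds methyl and aluminium syn across the terminal alkyne (methyl to the internal carbon), and the derived alanate opens ethylene oxide with retention, so the E C1=C10 alkene and the C2–C3 unit are in place.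

Step 3
Reactants: 5 (3E)-6-[(4-methoxyphenyl)methoxy]-4-methylhex-3-en-1-ol
Product: 6 (3E)-6-[(4-methoxyphenyl)methoxy]-4-methylhex-3-enal
Conditions: Dess–Martin periodinane, NaHCO3, CH2Cl2, 0 °C; used at once
Reagents that add atoms: none
Why: Dess–Martin oxidation under buffered, non-basic conditions should give the β,γ-unsaturated aldehyde without migration of the alkene into conjugation.

Step 4
Reactants: 7 (5S)-5-(hydroxymethyl)oxolan-2-one
Product: 8 (2S)-5-oxooxolane-2-carbaldehyde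
Conditions: Dess–Martin periodinane, CH2Cl2, 0 °C to rt; filtered through Celite, used crude
Reagents that add atoms: none
Why: Dess–Martin oxidation without base or aqueous work-up should keep the C6 stereocentre, which comes from the chiral pool.

Step 5
Reactants: 8 (2S)-5-oxooxolane-2-carbaldehyde
Product: 9 (5S)-5-[(1Z)-2-iodoprop-1-en-1-yl]oxolan-2-one
Conditions: [EtPPh3]I, n-BuLi, THF, 0 °C; I2, −78 °C; NaN(SiMe3)2, −20 °C; then 8, −78 °C to −20 °C
Reagents that add atoms: ethyltriphenylphosphonium iodide, CC[P+](c1ccccc1)(c1ccccc1)c1ccccc1.[I-]; iodine, II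
Why: Stork–Zhao-type Wittig iodo-olefination with the α-iodo ylide Ph3P=C(I)CH3 gives, under kinetic control at low temperature, the trisubstituted vinyl iodide with iodine cis to C6 (Z), and the fast reaction limits epimerisation of the aldehyde.

Step 6
Reactants: 9 (5S)-5-[(1Z)-2-iodoprop-1-en-1-yl]oxolan-2-one; 6 (3E)-6-[(4-methoxyphenyl)methoxy]-4-methylhex-3-enal
Product: 10 (5S)-5-[(1Z,5E)-3-hydroxy-8-[(4-methoxyphenyl)methoxy]-2,6-dimethylocta-1,5-dien-1-yl]oxolan-2-one (both C3 epimers)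
Conditions: CrCl2 (6 equiv), NiCl2 (2 mol %), DMSO, rt
Reagents that add atoms: none
Why: Nozaki–Hiyama–Kishi coupling forms C3–C4 because the alkenylchromium species, generated with retention of the Z geometry, adds to the aldehyde and leaves the lactone alone; C3 is formed without control and is corrected in steps 7 and 8.

Step 7
Reactants: 10 (5S)-5-[(1Z,5E)-3-hydroxy-8-[(4-methoxyphenyl)methoxy]-2,6-dimethylocta-1,5-dien-1-yl]oxolan-2-one (both C3 epimers)
Product: 11 (5S)-5-[(1Z,5E)-8-[(4-methoxyphenyl)methoxy]-2,6-dimethyl-3-oxoocta-1,5-dien-1-yl]oxolan-2-one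
Conditions: Dess–Martin periodinane, NaHCO3, CH2Cl2, 0 °C
Reagents that add atoms: none
Why: Dess–Martin oxidation converges both allylic alcohol epimers on one Z enone under conditions that should leave the skipped C1=C10 alkene and the Z geometry untouched.

Step 8
Reactants: 11 (5S)-5-[(1Z,5E)-8-[(4-methoxyphenyl)methoxy]-2,6-dimethyl-3-oxoocta-1,5-dien-1-yl]oxolan-2-one
Product: 12 (5S)-5-[(1Z,3S,5E)-3-hydroxy-8-[(4-methoxyphenyl)methoxy]-2,6-dimethylocta-1,5-dien-1-yl]oxolan-2-one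
Conditions: (R)-2-methyl-CBS-oxazaborolidine (0.3 equiv), catecholborane, toluene, −78 °C
Reagents that add atoms: none
Why: In this Corey–Bakshi–Shibata reduction the (R)-oxazaborolidine binds the ketone with the α-methylalkenyl group as the large and the C2 methylene as the small substituent, so hydride should go to the face that gives the 3S alcohol, and the lactone is inert at −78 °C.

Step 9
Reactants: 12 (5S)-5-[(1Z,3S,5E)-3-hydroxy-8-[(4-methoxyphenyl)methoxy]-2,6-dimethylocta-1,5-dien-1-yl]oxolan-2-one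
Product: 13 (5S)-5-[(1Z,3S,5E)-3-[(tert-butyldimethylsilyl)oxy]-8-[(4-methoxyphenyl)methoxy]-2,6-dimethylocta-1,5-dien-1-yl]oxolan-2-one
Conditions: TBSOTf, 2,6-lutidine, CH2Cl2, −78 °C
Reagents that add atoms: tert-butyldimethylsilyl triflate, CC(C)(C)[Si](C)(C)OS(=O)(=O)C(F)(F)F
Why: Silylation of the hindered allylic alcohol with the silyl triflate and a non-nucleophilic base installs the C3 ether that is carried to the last step.

Step 10
Reactants: 13 (5S)-5-[(1Z,3S,5E)-3-[(tert-butyldimethylsilyl)oxy]-8-[(4-methoxyphenyl)methoxy]-2,6-dimethylocta-1,5-dien-1-yl]oxolan-2-one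
Product: 14 (5S)-5-[(1Z,3S)-3-[(tert-butyldimethylsilyl)oxy]-4-[(2R,3R)-3-{2-[(4-methoxyphenyl)methoxy]ethyl}-3-methyloxiran-2-yl]-2-methylbut-1-en-1-yl]oxolan-2-one
Conditions: D-fructose-derived Shi ketone (0.3 equiv), KHSO5 (Oxone), K2CO3, Bu4NHSO4, Na2B4O7 buffer, MeCN/CH2(OMe)2/H2O, 0 °C
Reagents that add atoms: potassium peroxymonosulfate, [K+].[O-]S(=O)(=O)OO
Why: In the Shi epoxidation the chiral dioxirane transfers oxygen through a spiro transition state to one face of the E trisubstituted C1=C10 alkene to give the 1R,10R epoxide, while the Z C4=C5 alkene should stay because it is cis-substituted, shielded by the silyl ether and deactivated by two allylic oxygens.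

Step 11
Reactants: 14 (5S)-5-[(1Z,3S)-3-[(tert-butyldimethylsilyl)oxy]-4-[(2R,3R)-3-{2-[(4-methoxyphenyl)methoxy]ethyl}-3-methyloxiran-2-yl]-2-methylbut-1-en-1-yl]oxolan-2-one
Product: 18 (5S)-5-[(1Z,3S)-3-[(tert-butyldimethylsilyl)oxy]-4-[(2R,3R)-3-{2-[(4-methoxyphenyl)methoxy]ethyl}-3-methyloxiran-2-yl]-2-methylbut-1-en-1-yl]furan-2(5H)-one, via lithium enolate 15 (not isolated), via α-phenylselanyl lactone 16 (not isolated), via selenoxide 17 (not isolated)
Conditions: LiN(SiMe3)2, THF, −78 °C; PhSeBr, −78 °C; then pyridine, 30% H2O2, 0 °C to rt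
Reagents that add atoms: none
Why: α-Selenenylation of the lactone enolate followed by selenoxide syn-elimination places the C7=C11 double bond (the only β-hydrogens are on C7), and the base-labile C6 centre of the γ-alkenyl butenolide meets only neutral steps from here on.

Step 12
Reactants: 18 (5S)-5-[(1Z,3S)-3-[(tert-butyldimethylsilyl)oxy]-4-[(2R,3R)-3-{2-[(4-methoxyphenyl)methoxy]ethyl}-3-methyloxiran-2-yl]-2-methylbut-1-en-1-yl]furan-2(5H)-one
Product: 19 (5S)-5-[(1Z,3S)-3-[(tert-butyldimethylsilyl)oxy]-4-[(2R,3R)-3-(2-hydroxyethyl)-3-methyloxiran-2-yl]-2-methylbut-1-en-1-yl]furan-2(5H)-one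
Conditions: DDQ, CH2Cl2/pH 7 phosphate buffer, 0 °C
Reagents that add atoms: none
Why: Oxidative cleavage of the 4-methoxybenzyl ether by DDQ frees the C8 alcohol without acid or base, so the epoxide, the silyl ether and the butenolide should persist.

Step 13
Reactants: 19 (5S)-5-[(1Z,3S)-3-[(tert-butyldimethylsilyl)oxy]-4-[(2R,3R)-3-(2-hydroxyethyl)-3-methyloxiran-2-yl]-2-methylbut-1-en-1-yl]furan-2(5H)-one
Product: 21 2-[(2R,3R)-3-{(2S,3Z)-2-[(tert-butyldimethylsilyl)oxy]-3-methyl-4-[(2S)-5-oxo-2,5-dihydrofuran-2-yl]but-3-en-1-yl}-2-methyloxiran-2-yl]acetic acid, via aldehyde 20 (not isolated)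
Conditions: TEMPO (0.2 equiv), PhI(OAc)2, MeCN/pH 7 phosphate buffer, 0 °C to rt
Reagents that add atoms: water, O
Why: The oxoammonium oxidation (TEMPO with PhI(OAc)2) takes the primary alcohol through the aldehyde hydrate to the acid in one flask near neutral pH, which avoids base-induced β-elimination of the 1,10-epoxide in the β,γ-epoxy aldehyde.

Step 14
Reactants: 21 2-[(2R,3R)-3-{(2S,3Z)-2-[(tert-butyldimethylsilyl)oxy]-3-methyl-4-[(2S)-5-oxo-2,5-dihydrofuran-2-yl]but-3-en-1-yl}-2-methyloxiran-2-yl]acetic acid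
Product: 22 Se-phenyl 2-[(2R,3R)-3-{(2S,3Z)-2-[(tert-butyldimethylsilyl)oxy]-3-methyl-4-[(2S)-5-oxo-2,5-dihydrofuran-2-yl]but-3-en-1-yl}-2-methyloxiran-2-yl]ethaneselenoate
Conditions: N-(phenylseleno)phthalimide, Bu3P, CH2Cl2, −20 °C to 0 °C
Reagents that add atoms: N-(phenylseleno)phthalimide, O=C1c2ccccc2C(=O)N1[Se]c1ccccc1
Why: In this redox-condensation selenoesterification the acyloxyphosphonium ion formed from the acid is attacked by phenylselenide under neutral conditions, with no free selenol or amine base that could add to or isomerise the butenolide.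

Step 15
Reactants: 22 Se-phenyl 2-[(2R,3R)-3-{(2S,3Z)-2-[(tert-butyldimethylsilyl)oxy]-3-methyl-4-[(2S)-5-oxo-2,5-dihydrofuran-2-yl]but-3-en-1-yl}-2-methyloxiran-2-yl]ethaneselenoate
Product: 23 (1R,3S,4Z,6R,7S,10R)-3-[(tert-butyldimethylsilyl)oxy]-1,10-epoxy-8-oxo-13-norgermacr-4-en-12,6-olide
Conditions: (Me3Si)3SiH, AIBN, benzene (2 mM in 22), 80 °C, silane and initiator added over 8 h by syringe pump
Reagents that add atoms: none
Why: The silyl radical abstracts PhSe from 22 to give the C8 acyl radical, a nucleophilic σ-radical that adds to C7, the electron-poor β-carbon of the butenolide, and the C11 radical, stabilised by the C12 carbonyl, takes hydrogen from the silane and carries the chain. The closest known reaction type is the acyl radical macrocyclisation of ω-unsaturated acyl phenyl selenides onto enoates and enones. The ten-membered ring C1–C10 closes in the 10-exo-trig mode, C11 staying outside the new ring. The new stereocentre C7 is controlled by C6: the flat butenolide carries the C5 chain on one face, and C8 should bond to the opposite face, which gives the trans-fused 12,6-lactone. The step needs C7 to win over the C4=C5 alkene and ring closure to win over hydrogen transfer and loss of CO. The first follows from polarity matching (electron-poor C7 against an electron-rich trisubstituted alkene), the second from the slow hydrogen donor kept at low concentration and from the slow decarbonylation of a primary acyl radical.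

Step 16
Reactants: 23 (1R,3S,4Z,6R,7S,10R)-3-[(tert-butyldimethylsilyl)oxy]-1,10-epoxy-8-oxo-13-norgermacr-4-en-12,6-olide
Product: 24 (1R,3S,4Z,6R,7R,8R,10R)-3-[(tert-butyldimethylsilyl)oxy]-1,10-epoxy-8-hydroxy-13-norgermacr-4-en-12,6-olide
Conditions: NaBH4, MeOH/THF, −78 °C to −40 °C
Reagents that add atoms: none
Why: Borohydride reduces the ketone faster than the lactone, and by substrate control hydride should come to the outer face of C8=O, away from C11 and the C14 methyl, to give the 8R (8β) alcohol.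

Step 17
Reactants: 25 angelic acid, (2Z)-2-methylbut-2-enoic acid
Product: 26 (2Z)-2-methylbut-2-en-1-ol
Conditions: LiAlH4, Et2O, 0 °C
Reagents that add atoms: none
Why: Hydride reduction of the carboxylic acid gives the allylic alcohol and leaves the Z trisubstituted alkene in place.

Step 18
Reactants: 26 (2Z)-2-methylbut-2-en-1-ol
Product: 27 [(2S,3R)-2,3-dimethyloxiran-2-yl]methanol
Conditions: Ti(OiPr)4 (10 mol %), L-(+)-diethyl tartrate (12 mol %), t-BuOOH, 4 Å MS, CH2Cl2, −20 °C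
Reagents that add atoms: tert-butyl hydroperoxide, CC(C)(C)OO
Why: In the Sharpless asymmetric epoxidation the titanium complex of L-(+)-diethyl tartrate delivers oxygen to the same enantioface as with other primary allylic alcohols, which here should give the 2S,3R epoxy alcohol.

Step 19
Reactants: 27 [(2S,3R)-2,3-dimethyloxiran-2-yl]methanol
Product: 28 (2R,3R)-2,3-dimethyloxirane-2-carboxylic acid (epoxyangelic acid)
Conditions: RuCl3·xH2O (2 mol %), NaIO4, CCl4/MeCN/H2O, rt
Reagents that add atoms: sodium periodate, [Na+].[O-]I(=O)(=O)=O; water, O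
Why: Catalytic RuO4 oxidation (RuCl3 with NaIO4) turns the epoxy alcohol into the glycidic acid without touching the epoxide, and the C2 descriptor changes from S to R only through the change in CIP priorities.

Step 20
Reactants: 28 (2R,3R)-2,3-dimethyloxirane-2-carboxylic acid; 24 (1R,3S,4Z,6R,7R,8R,10R)-3-[(tert-butyldimethylsilyl)oxy]-1,10-epoxy-8-hydroxy-13-norgermacr-4-en-12,6-olide
Product: 30 (1R,3S,4Z,6R,7R,8R,10R)-3-[(tert-butyldimethylsilyl)oxy]-8-{[(2R,3R)-2,3-dimethyloxirane-2-carbonyl]oxy}-1,10-epoxy-13-norgermacr-4-en-12,6-olide, via mixed anhydride 29 (not isolated)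
Conditions: 2,4,6-Cl3C6H2COCl, Et3N, toluene, rt; then 24, DMAP, toluene, rt
Reagents that add atoms: none
Why: In the Yamaguchi esterification DMAP attacks the less shielded carbonyl of the mixed anhydride, and the acylpyridinium ion acylates the C8 hydroxyl with retention at C8, before any enolate chemistry that could move the lactone to O8.

Step 21
Reactants: 30 (1R,3S,4Z,6R,7R,8R,10R)-3-[(tert-butyldimethylsilyl)oxy]-8-{[(2R,3R)-2,3-dimethyloxirane-2-carbonyl]oxy}-1,10-epoxy-13-norgermacr-4-en-12,6-olide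
Product: 32 (1R,3S,4Z,6R,7R,8R,10R)-3-[(tert-butyldimethylsilyl)oxy]-13-(dimethylamino)-8-{[(2R,3R)-2,3-dimethyloxirane-2-carbonyl]oxy}-1,10-epoxygermacr-4-en-12,6-olide (both C11 epimers), via lithium enolate 31 (not isolated)
Conditions: LiN(SiMe3)2, THF, −78 °C; Me2N=CH2 I (Eschenmoser's salt), −78 °C to 0 °C
Reagents that add atoms: dimethylmethyleneammonium iodide, C[N+](C)=C.[I-]
Why: The Mannich reaction of the lactone enolate with Eschenmoser's salt adds C13 at C11, the only enolisable position because the epoxyangelate has a fully substituted α-carbon, and the configuration formed at C11 is lost in the next step.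

Step 22
Reactants: 32 (1R,3S,4Z,6R,7R,8R,10R)-3-[(tert-butyldimethylsilyl)oxy]-13-(dimethylamino)-8-{[(2R,3R)-2,3-dimethyloxirane-2-carbonyl]oxy}-1,10-epoxygermacr-4-en-12,6-olide
Product: 34 (1R,3S,4Z,6R,7R,8R,10R)-3-[(tert-butyldimethylsilyl)oxy]-8-{[(2R,3R)-2,3-dimethyloxirane-2-carbonyl]oxy}-1,10-epoxygermacra-4,11(13)-dien-12,6-olide, via ammonium iodide 33 (not isolated)
Conditions: MeI, CH2Cl2/MeOH, rt; then aq. NaHCO3, rt
Reagents that add atoms: none
Why: Quaternisation of the amine and E1cB (Hofmann-type) loss of trimethylamine from the β-ammonio lactone should give the exocyclic C11=C13 methylene under mild base.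

Step 23
Reactants: 34 (1R,3S,4Z,6R,7R,8R,10R)-3-[(tert-butyldimethylsilyl)oxy]-8-{[(2R,3R)-2,3-dimethyloxirane-2-carbonyl]oxy}-1,10-epoxygermacra-4,11(13)-dien-12,6-olide
Product: 35 (1R,3S,4Z,6R,7R,8R,10R)-8-{[(2R,3R)-2,3-dimethyloxirane-2-carbonyl]oxy}-1,10-epoxy-3-hydroxygermacra-4,11(13)-dien-12,6-olide (target)
Conditions: Bu4NF, AcOH (1:1), THF, 0 °C to rt
Reagents that add atoms: none
Why: Fluoride cleaves the Si–O bond, and the acetic acid buffer keeps the medium near neutral, so the α-methylene lactone, the ester and both epoxides should survive and acid-induced transannular opening of the 1,10-epoxide by the C4=C5 alkene is avoided.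

**Compound list**

1 | but-3-yn-1-ol | C#CCCO | starting material
2 | 1-[(but-3-yn-1-yloxy)methyl]-4-methoxybenzene | C#CCCOCc1ccc(OC)cc1 | intermediate
3 | [(1E)-4-[(4-methoxyphenyl)methoxy]-2-methylbut-1-en-1-yl]dimethylalane | C[Al](C)/C=C(\C)CCOCc1ccc(OC)cc1 | intermediate
4 | lithium butyl[(1E)-4-[(4-methoxyphenyl)methoxy]-2-methylbut-1-en-1-yl]dimethylalanate | [Li+].CCCC[Al-](C)(C)/C=C(\C)CCOCc1ccc(OC)cc1 | intermediate
5 | (3E)-6-[(4-methoxyphenyl)methoxy]-4-methylhex-3-en-1-ol | COc1ccc(COCC/C(C)=C/CCO)cc1 | intermediate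
6 | (3E)-6-[(4-methoxyphenyl)methoxy]-4-methylhex-3-enal | COc1ccc(COCC/C(C)=C/CC=O)cc1 | intermediate
7 | (5S)-5-(hydroxymethyl)oxolan-2-one | O=C1CC[C@@H](CO)O1 | starting material
8 | (2S)-5-oxooxolane-2-carbaldehyde | O=C[C@@H]1CCC(=O)O1 | intermediate
9 | (5S)-5-[(1Z)-2-iodoprop-1-en-1-yl]oxolan-2-one | C/C(I)=C/[C@@H]1CCC(=O)O1 | intermediate
10 | (5S)-5-[(1Z,5E)-3-hydroxy-8-[(4-methoxyphenyl)methoxy]-2,6-dimethylocta-1,5-dien-1-yl]oxolan-2-one, both C3 epimers | COc1ccc(COCC/C(C)=C/CC(O)/C(C)=C\[C@@H]2CCC(=O)O2)cc1 | intermediate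
11 | (5S)-5-[(1Z,5E)-8-[(4-methoxyphenyl)methoxy]-2,6-dimethyl-3-oxoocta-1,5-dien-1-yl]oxolan-2-one | COc1ccc(COCC/C(C)=C/CC(=O)/C(C)=C\[C@@H]2CCC(=O)O2)cc1 | intermediate
12 | (5S)-5-[(1Z,3S,5E)-3-hydroxy-8-[(4-methoxyphenyl)methoxy]-2,6-dimethylocta-1,5-dien-1-yl]oxolan-2-one | COc1ccc(COCC/C(C)=C/C[C@H](O)/C(C)=C\[C@@H]2CCC(=O)O2)cc1 | intermediate
13 | (5S)-5-[(1Z,3S,5E)-3-[(tert-butyldimethylsilyl)oxy]-8-[(4-methoxyphenyl)methoxy]-2,6-dimethylocta-1,5-dien-1-yl]oxolan-2-one | COc1ccc(COCC/C(C)=C/C[C@H](O[Si](C)(C)C(C)(C)C)/C(C)=C\[C@@H]2CCC(=O)O2)cc1 | intermediate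
14 | (5S)-5-[(1Z,3S)-3-[(tert-butyldimethylsilyl)oxy]-4-[(2R,3R)-3-{2-[(4-methoxyphenyl)methoxy]ethyl}-3-methyloxiran-2-yl]-2-methylbut-1-en-1-yl]oxolan-2-one | COc1ccc(COCC[C@@]2(C)O[C@@H]2C[C@H](O[Si](C)(C)C(C)(C)C)/C(C)=C\[C@@H]3CCC(=O)O3)cc1 | intermediate
15 | lithium enolate of 14 (C11=C12–OLi) | [Li+].COc1ccc(COCC[C@@]2(C)O[C@@H]2C[C@H](O[Si](C)(C)C(C)(C)C)/C(C)=C\[C@@H]3CC=C([O-])O3)cc1 | intermediate
16 | 14 bearing a phenylselanyl group on C11 (lactone α-carbon), both C11 epimers | COc1ccc(COCC[C@@]2(C)O[C@@H]2C[C@H](O[Si](C)(C)C(C)(C)C)/C(C)=C\[C@@H]3CC([Se]c4ccccc4)C(=O)O3)cc1 | intermediate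
17 | selenoxide of 16 | COc1ccc(COCC[C@@]2(C)O[C@@H]2C[C@H](O[Si](C)(C)C(C)(C)C)/C(C)=C\[C@@H]3CC([Se](=O)c4ccccc4)C(=O)O3)cc1 | intermediate
18 | (5S)-5-[(1Z,3S)-3-[(tert-butyldimethylsilyl)oxy]-4-[(2R,3R)-3-{2-[(4-methoxyphenyl)methoxy]ethyl}-3-methyloxiran-2-yl]-2-methylbut-1-en-1-yl]furan-2(5H)-one | COc1ccc(COCC[C@@]2(C)O[C@@H]2C[C@H](O[Si](C)(C)C(C)(C)C)/C(C)=C\[C@@H]3C=CC(=O)O3)cc1 | intermediate
19 | (5S)-5-[(1Z,3S)-3-[(tert-butyldimethylsilyl)oxy]-4-[(2R,3R)-3-(2-hydroxyethyl)-3-methyloxiran-2-yl]-2-methylbut-1-en-1-yl]furan-2(5H)-one | OCC[C@@]1(C)O[C@@H]1C[C@H](O[Si](C)(C)C(C)(C)C)/C(C)=C\[C@@H]2C=CC(=O)O2 | intermediate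
20 | (5S)-5-[(1Z,3S)-3-[(tert-butyldimethylsilyl)oxy]-2-methyl-4-[(2R,3R)-3-methyl-3-(2-oxoethyl)oxiran-2-yl]but-1-en-1-yl]furan-2(5H)-one | O=CC[C@@]1(C)O[C@@H]1C[C@H](O[Si](C)(C)C(C)(C)C)/C(C)=C\[C@@H]2C=CC(=O)O2 | intermediate
21 | 2-[(2R,3R)-3-{(2S,3Z)-2-[(tert-butyldimethylsilyl)oxy]-3-methyl-4-[(2S)-5-oxo-2,5-dihydrofuran-2-yl]but-3-en-1-yl}-2-methyloxiran-2-yl]acetic acid | OC(=O)C[C@@]1(C)O[C@@H]1C[C@H](O[Si](C)(C)C(C)(C)C)/C(C)=C\[C@@H]2C=CC(=O)O2 | intermediate
22 | Se-phenyl 2-[(2R,3R)-3-{(2S,3Z)-2-[(tert-butyldimethylsilyl)oxy]-3-methyl-4-[(2S)-5-oxo-2,5-dihydrofuran-2-yl]but-3-en-1-yl}-2-methyloxiran-2-yl]ethaneselenoate (key-step precursor) | O=C1C=C[C@H](O1)/C=C(/C)[C@@H](O[Si](C)(C)C(C)(C)C)C[C@H]2O[C@]2(C)CC(=O)[Se]c1ccccc1 | intermediate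
23 | (1R,3S,4Z,6R,7S,10R)-3-[(tert-butyldimethylsilyl)oxy]-1,10-epoxy-8-oxo-13-norgermacr-4-en-12,6-olide (key-step product) | C1C(=O)O[C@@H]2/C=C(/C)[C@@H](O[Si](C)(C)C(C)(C)C)C[C@H]3O[C@]3(C)CC(=O)[C@@H]12 | intermediate
24 | (1R,3S,4Z,6R,7R,8R,10R)-3-[(tert-butyldimethylsilyl)oxy]-1,10-epoxy-8-hydroxy-13-norgermacr-4-en-12,6-olide | C1C(=O)O[C@@H]2/C=C(/C)[C@@H](O[Si](C)(C)C(C)(C)C)C[C@H]3O[C@]3(C)C[C@@H](O)[C@@H]12 | intermediate
25 | angelic acid, (2Z)-2-methylbut-2-enoic acid | C/C=C(/C)C(=O)O | starting material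
26 | (2Z)-2-methylbut-2-en-1-ol | C/C=C(/C)CO | intermediate
27 | [(2S,3R)-2,3-dimethyloxiran-2-yl]methanol | OC[C@]1(C)O[C@@H]1C | intermediate
28 | (2R,3R)-2,3-dimethyloxirane-2-carboxylic acid | OC(=O)[C@]1(C)O[C@@H]1C | intermediate
29 | (2R,3R)-2,3-dimethyloxirane-2-carboxylic 2,4,6-trichlorobenzoic anhydride | O=C(OC(=O)[C@]1(C)O[C@@H]1C)c1c(Cl)cc(Cl)cc1Cl | intermediate
30 | (1R,3S,4Z,6R,7R,8R,10R)-3-[(tert-butyldimethylsilyl)oxy]-8-{[(2R,3R)-2,3-dimethyloxirane-2-carbonyl]oxy}-1,10-epoxy-13-norgermacr-4-en-12,6-olide | C1C(=O)O[C@@H]2/C=C(/C)[C@@H](O[Si](C)(C)C(C)(C)C)C[C@H]3O[C@]3(C)C[C@@H](OC(=O)[C@]3(C)O[C@@H]3C)[C@@H]12 | intermediate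
31 | lithium enolate of 30 (C11=C12–OLi) | C1=C([O-])O[C@@H]2/C=C(/C)[C@@H](O[Si](C)(C)C(C)(C)C)C[C@H]3O[C@]3(C)C[C@@H](OC(=O)[C@]3(C)O[C@@H]3C)[C@@H]12.[Li+] | intermediate
32 | (1R,3S,4Z,6R,7R,8R,10R)-3-[(tert-butyldimethylsilyl)oxy]-13-(dimethylamino)-8-{[(2R,3R)-2,3-dimethyloxirane-2-carbonyl]oxy}-1,10-epoxygermacr-4-en-12,6-olide, both C11 epimers | CN(C)CC1C(=O)O[C@@H]2/C=C(/C)[C@@H](O[Si](C)(C)C(C)(C)C)C[C@H]3O[C@]3(C)C[C@@H](OC(=O)[C@]3(C)O[C@@H]3C)[C@@H]12 | intermediate
33 | N-methyl ammonium iodide of 32 (13-trimethylammonio) | C[N+](C)(C)CC1C(=O)O[C@@H]2/C=C(/C)[C@@H](O[Si](C)(C)C(C)(C)C)C[C@H]3O[C@]3(C)C[C@@H](OC(=O)[C@]3(C)O[C@@H]3C)[C@@H]12.[I-] | intermediate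
34 | (1R,3S,4Z,6R,7R,8R,10R)-3-[(tert-butyldimethylsilyl)oxy]-8-{[(2R,3R)-2,3-dimethyloxirane-2-carbonyl]oxy}-1,10-epoxygermacra-4,11(13)-dien-12,6-olide | C=C1C(=O)O[C@@H]2/C=C(/C)[C@@H](O[Si](C)(C)C(C)(C)C)C[C@H]3O[C@]3(C)C[C@@H](OC(=O)[C@]3(C)O[C@@H]3C)[C@@H]12 | intermediate
35 | (1R,3S,4Z,6R,7R,8R,10R)-8-{[(2R,3R)-2,3-dimethyloxirane-2-carbonyl]oxy}-1,10-epoxy-3-hydroxygermacra-4,11(13)-dien-12,6-olide | C=C1C(=O)O[C@@H]2/C=C(/C)[C@@H](O)C[C@H]3O[C@]3(C)C[C@@H](OC(=O)[C@]3(C)O[C@@H]3C)[C@@H]12 | target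

**Step count and risks**

Total step count: 23. Longest linear sequence: 18 steps (steps 1–3, 6–16 and 20–23, from but-3-yn-1-ol).

Steps most likely to fail:

Step 15. What may go wrong: the ten-membered ring closes too slowly. Then hydrogen transfer to the acyl radical, loss of CO followed by opening of the 1,10-epoxide, or bonding to the wrong face of C7 takes over. The fallback sets out from 19. Dess–Martin oxidation gives aldehyde 20, this time isolated. SmI2 (THF, HMPA, t-BuOH, −78 °C, high dilution) converts it into the C8 ketyl radical anion, which adds to C7 of the butenolide in a reductive ketyl–olefin cyclisation and should give the 8-hydroxy lactone as a C8 epimer mixture F1. Dess–Martin oxidation of F1 gives 23, where the route is rejoined.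

Step 16. What may go wrong: hydride is delivered to the other face of the C8 carbonyl (low or reversed facial selectivity), or the C8 alkoxide moves the lactone to O8. The fallback sets out from 23. If reduction gives mainly the 8S alcohol F2, this epimer is esterified with 28 under Mitsunobu conditions (PPh3, DIAD, toluene, 0 °C to rt), which inverts C8 and gives 30, where the route is rejoined.

Step 21. What may go wrong: the C11 enolate attacks the neighbouring C8 ester carbonyl (acyl shift from oxygen to carbon), or it is trapped incompletely. The fallback sets out from 24 and postpones the ester. Silylation (Et3SiOTf, 2,6-lutidine, CH2Cl2, −78 °C) gives the 8-O-triethylsilyl ether F3. Its lithium enolate F4 (LiN(SiMe3)2, THF, −78 °C) is trapped with Eschenmoser's salt to give the Mannich base F5. MeI gives the ammonium iodide F6, and aq. NaHCO3 gives the α-methylene lactone F7. Bu4NF buffered with AcOH at −20 °C removes the triethylsilyl group ahead of the hindered TBS ether and gives the 8-hydroxy α-methylene lactone F8. Yamaguchi esterification of F8 with 28 (through 29) gives 34, where the route is rejoined.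

**Further compounds**

F1 | step 15 | 8-hydroxy lactone 24 together with its C8 epimer (mixture at C8) | C1C(=O)O[C@@H]2/C=C(/C)[C@@H](O[Si](C)(C)C(C)(C)C)C[C@H]3O[C@]3(C)CC(O)[C@@H]12
F2 | step 16 | (8S) epimer of 24 | C1C(=O)O[C@@H]2/C=C(/C)[C@@H](O[Si](C)(C)C(C)(C)C)C[C@H]3O[C@]3(C)C[C@H](O)[C@@H]12
F3 | step 21 | 8-O-triethylsilyl ether of 24 | C1C(=O)O[C@@H]2/C=C(/C)[C@@H](O[Si](C)(C)C(C)(C)C)C[C@H]3O[C@]3(C)C[C@@H](O[Si](CC)(CC)CC)[C@@H]12
F4 | step 21 | lithium enolate of F3 | C1=C([O-])O[C@@H]2/C=C(/C)[C@@H](O[Si](C)(C)C(C)(C)C)C[C@H]3O[C@]3(C)C[C@@H](O[Si](CC)(CC)CC)[C@@H]12.[Li+]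
F5 | step 21 | 13-(dimethylamino) Mannich base of F3, both C11 epimers | CN(C)CC1C(=O)O[C@@H]2/C=C(/C)[C@@H](O[Si](C)(C)C(C)(C)C)C[C@H]3O[C@]3(C)C[C@@H](O[Si](CC)(CC)CC)[C@@H]12
F6 | step 21 | N-methyl ammonium iodide of F5 | C[N+](C)(C)CC1C(=O)O[C@@H]2/C=C(/C)[C@@H](O[Si](C)(C)C(C)(C)C)C[C@H]3O[C@]3(C)C[C@@H](O[Si](CC)(CC)CC)[C@@H]12.[I-]
F7 | step 21 | 3-O-TBS 8-O-triethylsilyl 1,10-epoxy-3,8-dihydroxygermacra-4,11(13)-dien-12,6-olide | C=C1C(=O)O[C@@H]2/C=C(/C)[C@@H](O[Si](C)(C)C(C)(C)C)C[C@H]3O[C@]3(C)C[C@@H](O[Si](CC)(CC)CC)[C@@H]12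
F8 | step 21 | 3-O-TBS 1,10-epoxy-3,8-dihydroxygermacra-4,11(13)-dien-12,6-olide (free 8R hydroxyl) | C=C1C(=O)O[C@@H]2/C=C(/C)[C@@H](O[Si](C)(C)C(C)(C)C)C[C@H]3O[C@]3(C)C[C@@H](O)[C@@H]12
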